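The 18-membered ring (ring A: methoxy-bearing; B: meta-linked; C: phenolic; D: para-linked) holds two ArCH2–CH2Ar bridges, B–C and D–A; the central C–C bond of each is what remains when SO2 is cut out of a dibenzyl sulfone. Both bonds are therefore formed in one twofold Ramberg–Bäcklund reaction of a 20-membered macrocyclic bis(dibenzyl sulfone), which contracts the ring to the 18-membered bis-stilbene. The precursor already carries both diaryl ethers, the methoxy group and the phenol as its benzyl ether; it is built from two SNAr-derived diaryl ether halves by two benzylic thiolate alkylations, the second closing the macrocycle.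

Key step: step 12

Assumption: methyl 4-(benzyloxy)-3-hydroxybenzoate is taken as a purchasable building block; the alkene geometry of the bis-stilbene is not controlled, and the Z,Z isomer is drawn only for definiteness.

Structure check: the ring sizes (20 and 18 atoms), the substitution patterns of rings A–D and the atom counts of key-step precursor, key-step product and target agree with one another; no correction was needed. The target has no stereocentre.

Design remark: the formyl group sits on rings A and D and the ester on rings B and C. The two aldehyde-derived benzylic carbons therefore form the first thioether and the two ester-derived ones the second, with no protecting-group step; the ring C/D ether also comes from the strongly activated 4-fluorobenzaldehyde.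

**Route**

Step 1
Reactants: 1 2-fluoro-3-methoxybenzaldehyde; 2 methyl 3-hydroxybenzoate
Product: 3 methyl 3-(2-formyl-6-methoxyphenoxy)benzoate
Conditions: K2CO3, DMF, 120 °C
Reagents that add atoms: none
Why: Nucleophilic aromatic substitution (SNAr): the ortho-formyl group stabilises the anionic σ-adduct and fluoride is the best leaving group for addition–elimination, so the phenoxide of 2 should displace it while the methyl ester survives anhydrous carbonate.

Step 2
Reactants: 3 methyl 3-(2-formyl-6-methoxyphenoxy)benzoate
Product: 4 methyl 3-[2-(hydroxymethyl)-6-methoxyphenoxy]benzoate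
Conditions: NaBH4, MeOH/THF, 0 °C
Reagents that add atoms: none
Why: Chemoselective borohydride reduction: NaBH4 reduces the aldehyde quickly at 0 °C and leaves the methyl ester untouched.

Step 3
Reactants: 4 methyl 3-[2-(hydroxymethyl)-6-methoxyphenoxy]benzoate
Product: 5 methyl 3-[2-(bromomethyl)-6-methoxyphenoxy]benzoate
Conditions: PBr3, CH2Cl2, 0 °C
Reagents that add atoms: phosphorus tribromide, BrP(Br)Br
Why: Bromination of a primary benzylic alcohol with PBr3 (SN2 on the phosphite ester); ester and aryl ethers are inert under these conditions.

Step 4
Reactants: 6 methyl 4-(benzyloxy)-3-hydroxybenzoate; 7 4-fluorobenzaldehyde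
Product: 8 methyl 4-(benzyloxy)-3-(4-formylphenoxy)benzoate
Conditions: K2CO3, DMF, 110 °C
Reagents that add atoms: none
Why: SNAr: the para-formyl group makes 4-fluorobenzaldehyde a standard electrophile for phenoxides, and the phenol of 6 is the only nucleophile present.

Step 5
Reactants: 8 methyl 4-(benzyloxy)-3-(4-formylphenoxy)benzoate
Product: 9 methyl 4-(benzyloxy)-3-[4-(hydroxymethyl)phenoxy]benzoate
Conditions: NaBH4, MeOH/THF, 0 °C
Reagents that add atoms: none
Why: Chemoselective borohydride reduction of the aldehyde in the presence of the methyl ester and the benzyl ether.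

Step 6
Reactants: 9 methyl 4-(benzyloxy)-3-[4-(hydroxymethyl)phenoxy]benzoate
Product: 10 methyl 3-{4-[(acetylsulfanyl)methyl]phenoxy}-4-(benzyloxy)benzoate
Conditions: AcSH, PPh3, DIAD, THF, 0 °C to rt
Reagents that add atoms: thioacetic acid, CC(=O)S
Why: Mitsunobu reaction with a thioacid as the acidic partner: the primary benzylic alcohol is activated as its oxyphosphonium ion and displaced by thioacetate, which installs the masked thiol in one step.

Step 7
Reactants: 10 methyl 3-{4-[(acetylsulfanyl)methyl]phenoxy}-4-(benzyloxy)benzoate; 5 methyl 3-[2-(bromomethyl)-6-methoxyphenoxy]benzoate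
Product: 12 open-chain thioether diester (ring A–CH2–S–CH2–ring D; CO2Me on rings B and C), via benzylic thiol 11 (not isolated)
Conditions: K2CO3, degassed MeOH/THF, 0 °C to rt
Reagents that add atoms: none
Why: Thioacetate methanolysis followed by SN2 S-alkylation: the thiolate released in situ is far more nucleophilic than methoxide and should capture the benzylic bromide at once, while the methyl esters are degenerate in K2CO3/MeOH and exclusion of air suppresses disulfide formation.

Step 8
Reactants: 12 open-chain thioether diester
Product: 13 open-chain thioether diol (CH2OH on rings B and C)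
Conditions: LiAlH4, THF, 0 °C
Reagents that add atoms: none
Why: Hydride reduction of esters: LiAlH4 reduces both methyl esters to primary benzylic alcohols, while the thioether, the benzyl ether and the diaryl ethers do not react.

Step 9
Reactants: 13 open-chain thioether diol
Product: 14 open-chain thioether dibromide (CH2Br on rings B and C)
Conditions: CBr4, PPh3, CH2Cl2, 0 °C
Reagents that add atoms: carbon tetrabromide, BrC(Br)(Br)Br
Why: Appel reaction: both primary benzylic alcohols are converted into bromides under neutral conditions, which spare the benzyl ether and the thioether.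

Step 10
Reactants: 14 open-chain thioether dibromide
Product: 15 macrocyclic bis(dibenzyl sulfide) benzyl ether (20-membered ring)
Conditions: Na2S·9H2O, degassed EtOH/THF, slow addition of 14 at high dilution (about 1 mM), 60 °C
Reagents that add atoms: sodium sulfide, [Na+].[Na+].[S-2]
Why: Double SN2 thioether formation with sulfide as a one-atom linchpin: at high dilution the second displacement should be intramolecular and close the 20-membered ring, the classical thiacyclophane macrocyclisation.

Step 11
Reactants: 15 macrocyclic bis(dibenzyl sulfide) benzyl ether
Product: 17 macrocyclic bis(dibenzyl sulfone) benzyl ether (20-membered ring), via macrocyclic bis-sulfoxide 16 (not isolated)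
Conditions: mCPBA (4.5 equiv), CH2Cl2, 0 °C to rt
Reagents that add atoms: 3-chloroperbenzoic acid, OOC(=O)c1cccc(Cl)c1
Why: Peracid oxidation of sulfide to sulfone: sulfur is by far the most oxidisable site, excess mCPBA carries both sulfurs through the sulfoxide stage, and the molecule holds no alkene or amine that could compete.

Step 12
Reactants: 17 macrocyclic bis(dibenzyl sulfone) benzyl ether
Product: 20 macrocyclic bis-stilbene benzyl ether (18-membered ring; geometric mixture), via bis(α-bromo sulfone) 18 (not isolated), via bis-episulfone 19 (not isolated)
Conditions: C2Br2Cl4 (BrCl2C–CCl2Br, 2.5 equiv), KOH/Al2O3, t-BuOH/THF, 0 °C to rt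
Reagents that add atoms: none
Why: Each SO2 is flanked by two benzylic CH2 groups; KOH deprotonates one, the carbanion takes bromine from C2Br2Cl4 (which collapses to C2Cl4 and bromide), the carbanion at the other benzylic carbon displaces bromide in a 1,3-closure to the episulfone, and cheletropic loss of SO2 leaves the stilbene, the same sequence running independently at both bridges (18 and 19 show both bridges at the same stage). This is the Ramberg–Bäcklund reaction in its in situ halogenation variant, well established for dibenzyl sulfones. The 18-membered ring is not closed end to end: it arises by contraction of the 20-membered ring already present, each new C–C bond forming in a 3-exo-tet closure, so no macrocyclisation entropy is paid in this step. No stereocentre is created, and alkene geometry is left uncontrolled because both alkenes are hydrogenated in step 13. The selectivity needed is one halogenation per sulfone and no reaction elsewhere; it is secured because the four sulfonyl-benzylic CH2 groups are by far the most acidic positions, either α-carbon of a sulfone leads to the same alkene, the α-bromo sulfone closes faster than it is brominated again, and the phenol is masked as its benzyl ether.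

Step 13
Reactants: 20 macrocyclic bis-stilbene benzyl ether
Product: 21 target macrocycle (CNP0309263.0)
Conditions: H2 (1 atm), 10% Pd/C, EtOAc/EtOH, rt
Reagents that add atoms: none
Why: Heterogeneous catalytic hydrogenation with hydrogenolysis: Pd/C should saturate both stilbene double bonds whatever their geometry and cleave the aryl benzyl ether in the same operation, while the diaryl ethers and the methyl ether are stable.

**Compound list**

1 | 2-fluoro-3-methoxybenzaldehyde | COc1cccc(C=O)c1F | starting material
2 | methyl 3-hydroxybenzoate | COC(=O)c1cccc(O)c1 | starting material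
3 | methyl 3-(2-formyl-6-methoxyphenoxy)benzoate | COC(=O)c1cccc(Oc2c(OC)cccc2C=O)c1 | intermediate
4 | methyl 3-[2-(hydroxymethyl)-6-methoxyphenoxy]benzoate | COC(=O)c1cccc(Oc2c(OC)cccc2CO)c1 | intermediate
5 | methyl 3-[2-(bromomethyl)-6-methoxyphenoxy]benzoate | COC(=O)c1cccc(Oc2c(OC)cccc2CBr)c1 | intermediate
6 | methyl 4-(benzyloxy)-3-hydroxybenzoate | COC(=O)c1ccc(OCc2ccccc2)c(O)c1 | starting material
7 | 4-fluorobenzaldehyde | O=Cc1ccc(F)cc1 | starting material
8 | methyl 4-(benzyloxy)-3-(4-formylphenoxy)benzoate | COC(=O)c1ccc(OCc2ccccc2)c(Oc2ccc(C=O)cc2)c1 | intermediate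
9 | methyl 4-(benzyloxy)-3-[4-(hydroxymethyl)phenoxy]benzoate | COC(=O)c1ccc(OCc2ccccc2)c(Oc2ccc(CO)cc2)c1 | intermediate
10 | methyl 3-{4-[(acetylsulfanyl)methyl]phenoxy}-4-(benzyloxy)benzoate | COC(=O)c1ccc(OCc2ccccc2)c(Oc2ccc(CSC(C)=O)cc2)c1 | intermediate
11 | methyl 4-(benzyloxy)-3-[4-(sulfanylmethyl)phenoxy]benzoate (benzylic thiol) | COC(=O)c1ccc(OCc2ccccc2)c(Oc2ccc(CS)cc2)c1 | intermediate (not isolated)
12 | open-chain thioether diester: ring A benzylic CH2–S–CH2 ring D, CO2Me on rings B and C | COC(=O)c1cccc(Oc2c(OC)cccc2CSCc2ccc(Oc3cc(C(=O)OC)ccc3OCc3ccccc3)cc2)c1 | intermediate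
13 | open-chain thioether diol: CH2OH on rings B and C | OCc1cccc(Oc2c(OC)cccc2CSCc2ccc(Oc3cc(CO)ccc3OCc3ccccc3)cc2)c1 | intermediate
14 | open-chain thioether dibromide: CH2Br on rings B and C | BrCc1cccc(Oc2c(OC)cccc2CSCc2ccc(Oc3cc(CBr)ccc3OCc3ccccc3)cc2)c1 | intermediate
15 | 20-membered macrocyclic bis(dibenzyl sulfide), benzyl ether | COc1cccc2c1Oc1cccc(c1)CSCc1ccc(OCc3ccccc3)c(c1)Oc1ccc(cc1)CSC2 | intermediate
16 | 20-membered macrocyclic bis-sulfoxide, benzyl ether (mixture of sulfoxide stereoisomers) | COc1cccc2c1Oc1cccc(c1)CS(=O)Cc1ccc(OCc3ccccc3)c(c1)Oc1ccc(cc1)CS(=O)C2 | intermediate (not isolated)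
17 | 20-membered macrocyclic bis(dibenzyl sulfone), benzyl ether | COc1cccc2c1Oc1cccc(c1)CS(=O)(=O)Cc1ccc(OCc3ccccc3)c(c1)Oc1ccc(cc1)CS(=O)(=O)C2 | intermediate
18 | bis(α-bromo sulfone): one benzylic bromine per bridge, drawn on the ring B and ring A benzylic carbons (position immaterial; stereoisomer mixture) | COc1cccc2c1Oc1cccc(c1)C(Br)S(=O)(=O)Cc1ccc(OCc3ccccc3)c(c1)Oc1ccc(cc1)CS(=O)(=O)C2Br | intermediate (not isolated)
19 | bis-episulfone: each bridge a 2,3-diaryl thiirane 1,1-dioxide (stereoisomer mixture) | COc1cccc2c1Oc1cccc(c1)C1C(S1(=O)=O)c1ccc(OCc3ccccc3)c(c1)Oc1ccc(cc1)C1C2S1(=O)=O | intermediate (not isolated)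
20 | 18-membered macrocyclic bis-stilbene, benzyl ether (geometry not controlled; Z,Z drawn) | COc1cccc(/C=C\c2ccc(cc2)Oc2cc(ccc2OCc2ccccc2)/C=C\c2cccc(O3)c2)c13 | intermediate
21 | target CNP0309263.0: 18-membered bis(bibenzyl) macrocycle with ring A OMe and ring C OH | COc1cccc2c1Oc1cccc(c1)CCc1ccc(O)c(c1)Oc1ccc(cc1)CC2 | target

**Step count and risks**

Total step count: 13.
Longest linear sequence: 10 steps (steps 1–3 or 4–6, then 7–13).

Steps most likely to fail:

1. Step 12. Halogenation of the four benzylic sulfonyl positions may be uneven or excessive in the heterogeneous, strongly basic medium, and the sparingly soluble bis-sulfone may react incompletely, so that one bridge contracts while the other stalls or is degraded. The fallback sets out from 15 and comes back at 20. One halogen per bridge is placed at the sulfide oxidation level: N-chlorosuccinimide (2 equiv, CH2Cl2, 0 °C) should convert each dibenzyl sulfide into an α-chloro sulfide, giving the macrocyclic bis(α-chloro sulfide) F1. This is oxidised without delay with mCPBA to the macrocyclic bis(α-chloro sulfone) F2. Treatment of F2 with KOt-Bu in THF at −78 to 0 °C, homogeneous and free of any halogen source, should then complete the classical two-stage Ramberg–Bäcklund reaction and deliver 20.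

2. Step 10. Intermolecular thioether formation (linear oligomers, cyclic dimers) may outrun closure of the 20-membered ring, because the sulfide dianion can join two molecules before the second end finds its partner. The fallback sets out from 14 and comes back at 15. One equivalent of KSAc in acetone at 0 °C should give the two mono-substitution products, the ring B thioacetate/ring C bromide F3 and the ring B bromide/ring C thioacetate F4; unreacted 14 is recycled and the bis-thioacetate is removed. The F3/F4 mixture is then added slowly to Cs2CO3 in degassed MeOH/DMF at high dilution. The thiolate unmasked in situ closes onto the remaining benzylic bromide in a purely unimolecular step, and both regioisomers converge on 15.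

3. Step 1. Fluoride displacement at a carbon flanked by the formyl and the methoxy group may be sluggish, and the temperature needed may cause ester cleavage or aldehyde degradation. The fallback sets out from 2 and comes back at 3. The ether bond is made by copper catalysis instead of uncatalysed addition–elimination. Compound 2 is coupled with commercial 2-bromo-3-methoxybenzaldehyde (COc1cccc(C=O)c1Br) in an Ullmann diaryl ether synthesis (copper iodide CuI, N,N-dimethylglycine, Cs2CO3, dioxane, 100 °C), in which the ortho-formyl group should assist the copper insertion. The product is 3 itself, so no new intermediate arises.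

**Further compounds**

F1 | step 12 | macrocyclic bis(α-chloro sulfide), benzyl ether (chlorine drawn on the ring C and ring D benzylic carbons; stereoisomer mixture) | COc1cccc2c1Oc1cccc(c1)CSC(Cl)c1ccc(OCc3ccccc3)c(c1)Oc1ccc(cc1)C(Cl)SC2
F2 | step 12 | macrocyclic bis(α-chloro sulfone), benzyl ether (stereoisomer mixture) | COc1cccc2c1Oc1cccc(c1)CS(=O)(=O)C(Cl)c1ccc(OCc3ccccc3)c(c1)Oc1ccc(cc1)C(Cl)S(=O)(=O)C2
F3 | step 10 | open-chain thioether with CH2SAc on ring B and CH2Br on ring C | CC(=O)SCc1cccc(Oc2c(OC)cccc2CSCc2ccc(Oc3cc(CBr)ccc3OCc3ccccc3)cc2)c1
F4 | step 10 | open-chain thioether with CH2Br on ring B and CH2SAc on ring C | BrCc1cccc(Oc2c(OC)cccc2CSCc2ccc(Oc3cc(CSC(C)=O)ccc3OCc3ccccc3)cc2)c1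
F0 | step 1 | none | none
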